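**Strategy.** The dihydrofuran ring (O11, C11a, C6a, C6b, C10a) is mapped onto O1, C2, C3, C4a, C8a of a (2S)-flavanone-derived 3-diazochroman-4-one whose 2-aryl group is ring A with a free ortho hydroxyl (the future O5). Photochemical Wolff rearrangement shifts the aryl carbon C4a (C6b) from the carbonyl carbon to C3, contracting the pyranone to the dihydrobenzofuran and expelling the carbonyl carbon as a ketene, which becomes C6. The phenol adds to it, closing ring B as a lactone and fixing C6a cis to C11a. Lactone reduction, Mitsunobu closure and hydrogenation finish. The flavanone comes from a chalcone by asymmetric oxa-Michael cyclisation.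

Key step: step 6

Remark: the sense of induction of the cinchona thiourea in step 4 is not assigned in advance; the pseudoenantiomer that favours the 2S flavanone is used.

Step 1
Reactants: 1 2,4,6-trihydroxybenzaldehyde
Product: 2 4-(benzyloxy)-2,6-dihydroxybenzaldehyde
Conditions: BnBr (1.05 equiv), K2CO3 (1.0 equiv), DMF, 0 °C to rt
Reagents that add atoms: benzyl bromide, BrCc1ccccc1
Why: Williamson etherification; the 4-OH is the most acidic hydroxyl and the only one not hydrogen-bonded to the formyl group, so monoalkylation should occur there.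

Step 2
Reactants: 2 4-(benzyloxy)-2,6-dihydroxybenzaldehyde; 3 3-methylbut-2-enal
Product: 4 5-(benzyloxy)-7-hydroxy-2,2-dimethyl-2H-chromene-8-carbaldehyde
Conditions: ethylenediammonium diacetate (10 mol %), PhMe, 110 °C
Reagents that add atoms: none
Why: Knoevenagel-type condensation at ring carbon C-3 followed by oxa-6π-electrocyclisation of the ortho-quinone methide (formal (3+3) chromene annulation); the ring can close only on the free 2-OH because the other flanking oxygen is benzylated, which places the formyl group between the pyran oxygen and the remaining hydroxyl.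

Step 3
Reactants: 4 5-(benzyloxy)-7-hydroxy-2,2-dimethyl-2H-chromene-8-carbaldehyde; 5 1-(2-hydroxy-4-methoxyphenyl)ethan-1-one (paeonol)
Product: 6 (E)-3-[5-(benzyloxy)-7-hydroxy-2,2-dimethyl-2H-chromen-8-yl]-1-(2-hydroxy-4-methoxyphenyl)prop-2-en-1-one
Conditions: KOH (50% aq.), EtOH, rt; then AcOH to pH 6
Reagents that add atoms: none
Why: Claisen–Schmidt aldol condensation of the methyl ketone with the non-enolisable aldehyde; dehydration to the conjugated E-enone drives the reaction although the aldehyde is deactivated as its phenoxide.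

Step 4
Reactants: 6 (E)-3-[5-(benzyloxy)-7-hydroxy-2,2-dimethyl-2H-chromen-8-yl]-1-(2-hydroxy-4-methoxyphenyl)prop-2-en-1-one
Product: 7 (2S)-2-[5-(benzyloxy)-7-hydroxy-2,2-dimethyl-2H-chromen-8-yl]-7-methoxy-2,3-dihydro-4H-chromen-4-one
Conditions: epi-quinidine- or epi-quinine-derived 3,5-bis(trifluoromethyl)phenyl thiourea (10 mol %, pseudoenantiomer giving 7), PhMe, 25 °C
Reagents that add atoms: none
Why: Organocatalytic asymmetric intramolecular oxa-Michael addition (6-endo-trig) of the acyl-ring phenol to the enone; the thiourea binds the carbonyl and the quinuclidine activates the phenol, so the catalyst should select the face of the β-carbon and set C-2.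

Step 5
Reactants: 7 (2S)-2-[5-(benzyloxy)-7-hydroxy-2,2-dimethyl-2H-chromen-8-yl]-7-methoxy-2,3-dihydro-4H-chromen-4-one
Product: 9 (2R)-2-[5-(benzyloxy)-7-hydroxy-2,2-dimethyl-2H-chromen-8-yl]-3-diazo-7-methoxy-2,3-dihydro-4H-chromen-4-one, via trifluoroacetyl ketone 8 (not isolated)
Conditions: LiN(SiMe3)2 (3.3 equiv), THF, −78 °C; CF3CO2CH2CF3; then MsN3, Et3N, H2O, MeCN, rt
Reagents that add atoms: methanesulfonyl azide, CS(=O)(=O)N=[N+]=[N-] (supplies the N2 unit of 9); 2,2,2-trifluoroethyl trifluoroacetate, O=C(OCC(F)(F)F)C(F)(F)F (supplies the trifluoroacetyl group of 8, which is lost again)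
Why: Detrifluoroacetylative diazo transfer (Danheiser): kinetic enolisation at −78 °C and C-acylation activate C-3, the only enolisable position, so the sulfonyl azide transfers N2 under mild amine base with loss of the trifluoroacetyl group; C-2 is untouched and its descriptor becomes R only because the diazo carbon now outranks the aryl carbon.

Step 6
Reactants: 9 (2R)-2-[5-(benzyloxy)-7-hydroxy-2,2-dimethyl-2H-chromen-8-yl]-3-diazo-7-methoxy-2,3-dihydro-4H-chromen-4-one
Product: 11 (6aR,11aS)-3-(benzyloxy)-9-methoxy-6-oxopterocarpan bearing a 2,2-dimethyl-2H-pyran ring fused at C-1 (oxygen) and C-2 (cis lactone), via ketene 10 (not isolated)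
Conditions: hν (390 nm LED), anhydrous PhMe (0.01 M), 0 °C, argon
Reagents that add atoms: none
Why: Direct irradiation of the cyclic α-diazo ketone, locked s-cis, should expel N2 with concerted 1,2-shift of the aryl carbon C-4a from the carbonyl carbon to C-3 (Wolff rearrangement), as known for 2-diazo-1-tetralones and 3-diazochroman-4-ones, which give ring-contracted indane and dihydrobenzofuran acid derivatives. The dihydrofuran ring therefore arises by contraction of the six-membered pyranone, not by cyclisation, and the expelled carbonyl carbon becomes the ketene carbon of 10 (later C-6). Ring B closes by 6-exo-dig addition of the ortho phenol to the ketene carbon, and tautomerisation of the lactone enol sets C-6a. C-11a is carried over unchanged from C-2 of 9, and it controls C-6a because the three-atom tether from the C-11a aryl group can only span a cis 6/5 ring fusion. The step needs migration to outrun 1,2-hydride shift from C-2 and O–H insertion by the phenol; the concerted excited-state pathway of the s-cis diazo ketone, the absence of any metal and high dilution in an inert solvent should secure this.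

Step 7
Reactants: 11 (6aR,11aS)-3-(benzyloxy)-9-methoxy-6-oxopterocarpan bearing the fused 2,2-dimethyl-2H-pyran ring
Product: 12 [(2S,3S)-2-[5-(benzyloxy)-7-hydroxy-2,2-dimethyl-2H-chromen-8-yl]-6-methoxy-2,3-dihydro-1-benzofuran-3-yl]methanol (aryl and CH2OH cis)
Conditions: LiBH4, THF, 0 °C
Reagents that add atoms: none
Why: Borohydride reduction of the aryl ester lactone to the primary alcohol and the free phenol; the weakly basic hydride should add to the carbonyl faster than any β-elimination across C-6a/C-11a, and both stereocentres are spectators.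

Step 8
Reactants: 12 [(2S,3S)-2-[5-(benzyloxy)-7-hydroxy-2,2-dimethyl-2H-chromen-8-yl]-6-methoxy-2,3-dihydro-1-benzofuran-3-yl]methanol
Product: 13 (6aS,11aS)-3-(benzyloxy)-9-methoxypterocarpan bearing a 2,2-dimethyl-2H-pyran ring fused at C-1 (oxygen) and C-2
Conditions: PPh3, DIAD, THF, 0 °C to rt
Reagents that add atoms: none
Why: Intramolecular Mitsunobu etherification; the only free phenol displaces the activated primary hydroxyl (6-exo-tet) and closes ring B without touching either stereocentre.

Step 9
Reactants: 13 (6aS,11aS)-3-(benzyloxy)-9-methoxypterocarpan bearing the fused 2,2-dimethyl-2H-pyran ring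
Product: 14 (6aS,11aS)-9-methoxypterocarpan-3-ol bearing a 2,2-dimethyl-3,4-dihydro-2H-pyran ring fused at C-1 (oxygen) and C-2 (CNP0207547.1)
Conditions: H2 (1 atm), Pd/C (10%), EtOAc, rt
Reagents that add atoms: none
Why: Heterogeneous hydrogenation should saturate the cis-disubstituted chromene double bond and hydrogenolyse the benzyl ether in one operation; the benzylic C-11a–O bond of the cis-fused pterocarpan is cleaved much more slowly, so the reaction is stopped after uptake of two equivalents of hydrogen.

**Compound list**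

1 | 2,4,6-trihydroxybenzaldehyde | O=Cc1c(O)cc(O)cc1O | starting material
2 | 4-(benzyloxy)-2,6-dihydroxybenzaldehyde | O=Cc1c(O)cc(OCc2ccccc2)cc1O | intermediate
3 | 3-methylbut-2-enal | CC(C)=CC=O | starting material
4 | 5-(benzyloxy)-7-hydroxy-2,2-dimethyl-2H-chromene-8-carbaldehyde | O=Cc1c(O)cc(OCc2ccccc2)c2C=CC(C)(C)Oc12 | intermediate
5 | 1-(2-hydroxy-4-methoxyphenyl)ethan-1-one (paeonol) | CC(=O)c1ccc(OC)cc1O | starting material
6 | (E)-3-[5-(benzyloxy)-7-hydroxy-2,2-dimethyl-2H-chromen-8-yl]-1-(2-hydroxy-4-methoxyphenyl)prop-2-en-1-one | COc1ccc(C(=O)/C=C/c2c(O)cc(OCc3ccccc3)c3C=CC(C)(C)Oc23)c(O)c1 | intermediate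
7 | (2S)-2-[5-(benzyloxy)-7-hydroxy-2,2-dimethyl-2H-chromen-8-yl]-7-methoxy-2,3-dihydro-4H-chromen-4-one | COc1ccc2c(c1)O[C@H](c1c(O)cc(OCc3ccccc3)c3C=CC(C)(C)Oc13)CC2=O | intermediate
8 | (2S)-2-[5-(benzyloxy)-7-hydroxy-2,2-dimethyl-2H-chromen-8-yl]-7-methoxy-3-(trifluoroacetyl)-2,3-dihydro-4H-chromen-4-one (C-3 epimers and enol, not isolated) | COc1ccc2c(c1)O[C@H](c1c(O)cc(OCc3ccccc3)c3C=CC(C)(C)Oc13)C(C(=O)C(F)(F)F)C2=O | intermediate
9 | (2R)-2-[5-(benzyloxy)-7-hydroxy-2,2-dimethyl-2H-chromen-8-yl]-3-diazo-7-methoxy-2,3-dihydro-4H-chromen-4-one (same spatial arrangement at C-2 as 7) | COc1ccc2c(c1)O[C@H](c1c(O)cc(OCc3ccccc3)c3C=CC(C)(C)Oc13)C(=[N+]=[N-])C2=O | intermediate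
10 | (2R)-2-[5-(benzyloxy)-7-hydroxy-2,2-dimethyl-2H-chromen-8-yl]-6-methoxy-3-(oxomethylidene)-2,3-dihydro-1-benzofuran (ketene, not isolated) | COc1ccc2c(c1)O[C@H](c1c(O)cc(OCc3ccccc3)c3C=CC(C)(C)Oc13)C2=C=O | intermediate
11 | (6aR,11aS)-3-(benzyloxy)-9-methoxy-6-oxopterocarpan with a 2,2-dimethyl-2H-pyran ring fused at C-1 (oxygen) and C-2; cis-fused lactone | COc1ccc2c(c1)O[C@@H]1c3c(cc(OCc5ccccc5)c4c3OC(C)(C)C=C4)OC(=O)[C@H]21 | intermediate
12 | [(2S,3S)-2-[5-(benzyloxy)-7-hydroxy-2,2-dimethyl-2H-chromen-8-yl]-6-methoxy-2,3-dihydro-1-benzofuran-3-yl]methanol (2,3-cis) | COc1ccc2c(c1)O[C@H](c1c(O)cc(OCc3ccccc3)c3C=CC(C)(C)Oc13)[C@@H]2CO | intermediate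
13 | (6aS,11aS)-3-(benzyloxy)-9-methoxypterocarpan with a 2,2-dimethyl-2H-pyran ring fused at C-1 (oxygen) and C-2 | COc1ccc2c(c1)O[C@@H]1c3c(cc(OCc5ccccc5)c4c3OC(C)(C)C=C4)OC[C@H]21 | intermediate
14 | (6aS,11aS)-9-methoxypterocarpan-3-ol with a 2,2-dimethyl-3,4-dihydro-2H-pyran ring fused at C-1 (oxygen) and C-2 (CNP0207547.1) | COc1ccc2c(c1)O[C@@H]1c3c(cc(O)c4c3OC(C)(C)CC4)OC[C@H]21 | target

**Step count and risks**

Total steps: 9. Longest linear sequence: 9 steps (1 to 14); compounds 3 and 5 enter as purchased fragments.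

Steps most likely to fail:

1. Step 6 (Wolff ring contraction). What may go wrong: nitrogen may be lost through a free α-keto carbene instead of the concerted shift. Hydride migration from C-2 (aromatising to the flavone) or capture of the carbene by the neighbouring phenolic O–H would then compete, and the β-aryloxy lactone may eliminate across C-6a/C-11a on handling. Fallback (sets out from 9, returns at 12): the phenol of 9 is silylated (TBSCl, imidazole, DMF) to give O-silyl diazo ketone F1. Irradiation of F1 in MeOH/THF lets methanol take up the ketene, and protonation of the ester enol on the face away from the C-2 aryl group should give, under kinetic control, cis methyl ester F2. LiBH4 reduction then gives silylated cis alcohol F3, and Bu4NF removes the silyl group to give diol 12. Ring B is closed as in step 8, so no lactone is handled and no acidic O–H sits beside the diazo carbon.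

2. Step 4 (asymmetric oxa-Michael cyclisation). What may go wrong: the ring closure is reversible and may be slow and poorly face-selective at the electron-rich, doubly ortho-substituted β-carbon, so the enantiomeric purity may drift toward the racemate. Fallback (sets out from 6, returns at 7): uncatalysed closure (NaOAc, EtOH, reflux) gives racemic flavanone F4. Kinetic resolution by asymmetric transfer hydrogenation follows, with RuCl(p-cymene)[(R,R)-TsDPEN] (or its antipode, whichever reduces the 2R ketone faster) in HCO2H/Et3N. The 2R enantiomer is reduced to cis-flavan-4-ol F5 and unreacted 7 is recovered.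

3. Step 5 (diazo transfer). What may go wrong: β-elimination of the ring oxygen from the lithium enolate (retro-oxa-Michael opening to the chalcone) and reclosure would scramble C-2, and O-acylation of the phenol consumes reagent. Fallback (sets out from 7, returns at 9): condensation of 7 with tert-butoxybis(dimethylamino)methane (PhMe, 60 °C) gives enaminone F6. Diazo transfer with cleavage of the aminomethylene group by MsN3 in MeCN at rt then gives 9, and no metal enolate is formed.

**Further compounds**

F1 | step 6 | (2R)-2-[5-(benzyloxy)-7-[(tert-butyldimethylsilyl)oxy]-2,2-dimethyl-2H-chromen-8-yl]-3-diazo-7-methoxy-2,3-dihydro-4H-chromen-4-one | COc1ccc2c(c1)O[C@H](c1c(O[Si](C)(C)C(C)(C)C)cc(OCc3ccccc3)c3C=CC(C)(C)Oc13)C(=[N+]=[N-])C2=O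
F2 | step 6 | methyl (2S,3R)-2-[5-(benzyloxy)-7-[(tert-butyldimethylsilyl)oxy]-2,2-dimethyl-2H-chromen-8-yl]-6-methoxy-2,3-dihydro-1-benzofuran-3-carboxylate (2,3-cis) | COc1ccc2c(c1)O[C@H](c1c(O[Si](C)(C)C(C)(C)C)cc(OCc3ccccc3)c3C=CC(C)(C)Oc13)[C@@H]2C(=O)OC
F3 | step 6 | [(2S,3S)-2-[5-(benzyloxy)-7-[(tert-butyldimethylsilyl)oxy]-2,2-dimethyl-2H-chromen-8-yl]-6-methoxy-2,3-dihydro-1-benzofuran-3-yl]methanol (2,3-cis) | COc1ccc2c(c1)O[C@H](c1c(O[Si](C)(C)C(C)(C)C)cc(OCc3ccccc3)c3C=CC(C)(C)Oc13)[C@@H]2CO
F4 | step 4 | racemic 2-[5-(benzyloxy)-7-hydroxy-2,2-dimethyl-2H-chromen-8-yl]-7-methoxy-2,3-dihydro-4H-chromen-4-one | COc1ccc2c(c1)OC(c1c(O)cc(OCc3ccccc3)c3C=CC(C)(C)Oc13)CC2=O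
F5 | step 4 | (2R,4R)-2-[5-(benzyloxy)-7-hydroxy-2,2-dimethyl-2H-chromen-8-yl]-7-methoxy-3,4-dihydro-2H-chromen-4-ol (2,4-cis) | COc1ccc2c(c1)O[C@@H](c1c(O)cc(OCc3ccccc3)c3C=CC(C)(C)Oc13)C[C@H]2O
F6 | step 5 | (2R)-2-[5-(benzyloxy)-7-hydroxy-2,2-dimethyl-2H-chromen-8-yl]-3-[(dimethylamino)methylidene]-7-methoxy-2,3-dihydro-4H-chromen-4-one (C-2 arranged as in 7) | COc1ccc2c(c1)O[C@H](c1c(O)cc(OCc3ccccc3)c3C=CC(C)(C)Oc13)C(=CN(C)C)C2=O
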